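**Plan**

1. Retrosynthesis: cut C–prenyl at the C(Me)(prenyl) carbon, then C–acyl, then the cyclohexane C(OH)Me (back to C=CH2), then the spiro C–CH2 bond by a retro-[3,3] shift to an aryl allyl ether, then ArO–CH2, Ar–CH2 and the cyclopentane ring-fusion C–C bond. This leads to (S)-linalool, an iodophenol, (R)-2-methylbutanoic acid and prenyl acetate.
2. Forward order: cyclopentane by magnesium-ene cyclisation, aryl–CH2 bond by Negishi coupling, eight-membered ether ring by Mitsunobu closure, two-atom ring contraction to the spiro cyclohexane with dearomatisation of the arene to the future trione ring, then tertiary alcohol, trione unmasking, C-acylation and C-prenylation.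
3. Enabling feature: in the spiro cyclohexane the carbinol carbon C(OH)Me lies between the CH2 on the spiro carbon and a ring-fusion CH, so as C(=CH2) it is the central carbon of an allyl unit. The spiro carbon is an ortho carbon of a phloroglucinol whose neighbouring oxygen (the later C=O next to the acyl-bearing carbon) can carry that allyl unit. The ring O–C(aryl)–C(spiro)–CH2–CH–CH–C(=CH2)–CH2 (8 atoms) is therefore a Claisen substrate that contracts to the carbocycle C(spiro)–CH2–CH–CH–C(=CH2)–CH2 (6 atoms).
4. Stereochemistry: the cyclopentanol carbon comes from (S)-linalool; both ring-fusion carbons from the cis-selective, alkoxide-chelated magnesium-ene step; the spiro carbon from the bicyclo[3.3.1]-like Claisen transition state, in which the tether oxygen fixes which carbonyl lies on which face; the cyclohexanol carbon from face-selective radical hydration; the side-chain centre from (R)-2-methylbutanoic acid; C(Me)(prenyl) from ligand-controlled palladium prenylation.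

Key step: step 10

Remark: (S)-(+)-linalool is taken as a commercial compound of high enantiomeric purity, and enolised triones are drawn as one tautomer.

**Route**

Step 1
Reactants: 1 2,6-dimethoxytoluene
Product: 3 3,5-dimethoxy-4-methylphenol, via aryl pinacol boronate 2 (not isolated)
Conditions: [Ir(OMe)(cod)]2 (1.5 mol%), dtbpy (3 mol%), B2pin2 (1.0 equiv), THF, 80 °C; then 30% aq. H2O2, NaOH, 0 °C to rt
Reagents that add atoms: hydrogen peroxide, OO
Why: sterically governed iridium-catalysed C–H borylation should occur only at the C–H flanked by two hydrogens (para to the methyl group), and oxidation of the boronate in the same flask gives the phenol.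

Step 2
Reactants: 3 3,5-dimethoxy-4-methylphenol
Product: 4 2-iodo-3,5-dimethoxy-4-methylphenol
Conditions: NIS (1.0 equiv), MeCN, −20 °C
Reagents that add atoms: N-iodosuccinimide, O=C1CCC(=O)N1I
Why: electrophilic aromatic iodination at one of the two equivalent positions ortho to OH (para is blocked by methyl), with mono-substitution held by stoichiometry and low temperature.

Step 3
Reactants: 4 2-iodo-3,5-dimethoxy-4-methylphenol
Product: 5 tert-butyl(2-iodo-3,5-dimethoxy-4-methylphenoxy)dimethylsilane
Conditions: TBSCl, imidazole, DMF, rt
Reagents that add atoms: tert-butyldimethylsilyl chloride, C[Si](C)(Cl)C(C)(C)C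
Why: standard silylation masks the phenol against the organometallic and oxidative steps that follow and is removed in step 8.

Step 4
Reactants: 6 (S)-(+)-linalool
Product: 7 (2E,6S)-2,6-dimethylocta-2,7-diene-1,6-diol
Conditions: SeO2 (0.1 equiv), t-BuOOH (2 equiv), salicylic acid (0.1 equiv), CH2Cl2, rt
Reagents that add atoms: selenium dioxide, O=[Se]=O (oxygen carrier); tert-butyl hydroperoxide, CC(C)(C)OO (terminal oxidant)
Why: catalytic SeO2 allylic hydroxylation (ene reaction then [2,3] shift) is selective for the (E)-methyl group of the trisubstituted alkene, while the vinyl group has no allylic hydrogen and the carbinol stereocentre is untouched.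

Step 5
Reactants: 7 (2E,6S)-2,6-dimethylocta-2,7-diene-1,6-diol
Product: 9 (3S,6E)-8-chloro-3,7-dimethylocta-1,6-dien-3-ol, via allylic mesylate 8 (not isolated)
Conditions: MsCl, 2,4,6-collidine, LiCl, DMF, 0 °C
Reagents that add atoms: lithium chloride, [Li+].[Cl-]
Why: the primary allylic alcohol is mesylated selectively over the tertiary one and displaced in situ by chloride (SN2) without allylic transposition.

Step 6
Reactants: 9 (3S,6E)-8-chloro-3,7-dimethylocta-1,6-dien-3-ol; 5 tert-butyl(2-iodo-3,5-dimethoxy-4-methylphenoxy)dimethylsilane
Product: 13 tert-butyl(2-{[(1R,2S,5R)-2-hydroxy-2-methyl-5-(prop-1-en-2-yl)cyclopentyl]methyl}-3,5-dimethoxy-4-methylphenoxy)dimethylsilane, via open-chain allylmagnesium chloride 10 (not isolated), via cyclopentylmethylmagnesium chloride 11 (not isolated), via cyclopentylmethylzinc chloride 12 (not isolated)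
Conditions: i-PrMgCl (1.0 equiv), THF, −40 °C; Rieke Mg, −70 °C to rt, then 50 °C; ZnCl2 (1.2 equiv), 0 °C; then 5, Pd(OAc)2 (4 mol%), SPhos (8 mol%), 60 °C; aq. NH4Cl
Reagents that add atoms: none
Why: an intramolecular magnesium-ene cyclisation (the allyl γ-carbon bonds to the internal vinyl carbon while Mg moves to the terminal carbon) closes the cyclopentane with CH2Mg and isopropenyl cis, as is usual for five-ring formation, and with CH2Mg cis to the chloromagnesium alkoxide through O–Mg chelation, which together with the (S)-carbinol fixes both new ring centres as R, and transmetalation to zinc followed by Negishi coupling joins the primary alkyl group to the hindered aryl iodide.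

Step 7
Reactants: 13 the coupled silyl ether
Product: 14 2-[(1R,2R,3S)-2-{[2-(tert-butyldimethylsilyloxy)-4,6-dimethoxy-5-methylphenyl]methyl}-3-hydroxy-3-methylcyclopentyl]prop-2-en-1-ol
Conditions: SeO2 (0.3 equiv), t-BuOOH (2 equiv), CH2Cl2, 0 °C to rt
Reagents that add atoms: selenium dioxide, O=[Se]=O (oxygen carrier); tert-butyl hydroperoxide, CC(C)(C)OO (terminal oxidant)
Why: SeO2 allylic hydroxylation of a 1,1-disubstituted alkene prefers the methyl group over the ring methine, giving the 2-substituted allyl alcohol with the double bond unmoved and no stereocentre touched.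

Step 8
Reactants: 14 the silyl-protected allylic alcohol
Product: 15 2-{[(1R,2S,5R)-2-hydroxy-5-(3-hydroxyprop-1-en-2-yl)-2-methylcyclopentyl]methyl}-3,5-dimethoxy-4-methylphenol
Conditions: K2CO3, MeOH, rt
Reagents that add atoms: none
Why: aryl silyl ethers are cleaved by methanolic carbonate under conditions that leave the allylic and tertiary alcohols alone.

Step 9
Reactants: 15 the phenol diol
Product: 16 eight-membered aryl allyl ether: the phenol oxygen of 15 is bonded to the allylic CH2, ring atoms O, C(aryl)–O, C(aryl), ArCH2, CH, CH, C(=CH2), OCH2, cis-fused to the (S)-1-methylcyclopentan-1-ol (ring-fusion carbons R,R)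
Conditions: PPh3 (2 equiv), DIAD (2 equiv), toluene, 0.003 M, slow addition of 15, 0 °C to rt
Reagents that add atoms: none
Why: intramolecular Mitsunobu etherification of the neutral phenol with the primary allylic alcohol gives O-alkylation, the cis arrangement of the two arms on the cyclopentane pre-organises the eight-membered closure, the tertiary alcohol is inert, and SN2 or SN2′ attack give the same product because the allyl unit is symmetric.

Step 10
Reactants: 16 the eight-membered aryl allyl ether
Product: 17 (1'S,3a'R,7a'R)-1'-hydroxy-2,4-dimethoxy-1',3-dimethyl-4'-methylideneoctahydrospiro[cyclohexa-2,4-diene-1,6'-inden]-6-one, cis-fused, with the C-6 carbonyl on the face of H-3a' and H-7a'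
Conditions: PhNEt2, BHT (5 mol%), 180 °C, sealed tube, argon
Reagents that add atoms: none
Why: Proposed new method: on heating, 16 should undergo a concerted [3,3]-sigmatropic (aromatic Claisen) shift in which the exocyclic methylene carbon bonds to the substituted ortho carbon of the arene while the O–CH2 bond breaks, so the eight-membered ring contracts by two atoms to the six-membered carbocycle and the arene becomes a 3,5-dimethoxycyclohexa-2,4-dienone that cannot re-aromatise because the new carbon is quaternary. The closest known reaction types are the ortho-Claisen rearrangement onto a substituted ortho position, which gives isolable 6,6-disubstituted cyclohexa-2,4-dienones from phloroglucinol-type ethers, and ring-contracting sigmatropic shifts of cyclic allyl ethers; here release of medium-ring strain and the two vinylogous ester units of the dienone supply the driving force. The carbocycle closes in a 6-endo mode inside a bicyclo[3.3.1]-like transition state, the pericyclic chair and the nascent cyclohexane chair sharing the spiro carbon, the new CH2 and the central allyl carbon. The one new stereocentre, the spiro carbon, is controlled by the two ring-fusion carbons: the carbonyl that derives from the tether oxygen must sit axial on the side of the departing OCH2 bridge, and the cyclopentane avoids that bridge (its C–C(OH)Me bond equatorial), so this carbonyl ends on the face of the two ring-fusion hydrogens. The step needs attack at the substituted rather than the free ortho carbon, which is secured because the adduct at the free position is a medium-ring bridged dienone that could only aromatise to a [5]metacyclophane and therefore reverts. It also needs the absence of an onward Cope shift to the para carbon, which is secured because that shift would place a trans double bond in an eight-membered ring.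

Step 11
Reactants: 17 the spiro dienone with exocyclic methylene
Product: 18 (1'S,3a'R,4'S,7a'R)-1',4'-dihydroxy-2,4-dimethoxy-1',3,4'-trimethyloctahydrospiro[cyclohexa-2,4-diene-1,6'-inden]-6-one
Conditions: Co(acac)2 (0.2 equiv), PhSiH3 (2.5 equiv), O2 (1 atm), i-PrOH/CH2Cl2, rt
Reagents that add atoms: dioxygen, O=O
Why: in this Mukaiyama hydration, hydrogen-atom transfer from a cobalt hydride to the unhindered 1,1-disubstituted alkene gives the tertiary radical, which should take up O2 on the face of the cyclopentane ring (equatorial approach, near the cyclopentanol OH) because the axial face is screened by the syn-axial dienone carbonyl carbon, so OH ends cis to the five-membered ring and methyl cis to the ring-fusion hydrogens, while the donor-substituted dienone alkenes are poorer hydrogen-atom acceptors.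

Step 12
Reactants: 18 the dihydroxy dimethoxy dienone
Product: 19 (1'S,3a'R,4'S,7a'R)-1',4'-dihydroxy-1',3,4'-trimethyloctahydrospiro[cyclohexane-1,6'-indene]-2,4,6-trione (drawn as its dienol)
Conditions: 2 M NaOH, MeOH/H2O, 70 °C; then citric acid to pH 4, 0 °C
Reagents that add atoms: water, O (delivered as hydroxide from sodium hydroxide, [Na+].[OH-])
Why: vinylogous ester hydrolysis by addition–elimination of hydroxide at both methoxy-bearing carbons gives the filicinic acid-type trione, whose delocalised anion shields the non-enolisable 1,3-dicarbonyl unit at the spiro carbon from retro-Claisen cleavage, and the mild acidification avoids ionising the tertiary alcohols.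

Step 13
Reactants: 19 the spiro trione; 20 (R)-2-methylbutanoic acid
Product: 22 5-[(2R)-2-methylbutanoyl] derivative of 19 (acyl group on the only unsubstituted ring carbon, enolised triketone), via O-acyl enol ester 21 (not isolated)
Conditions: DCC (1.1 equiv), DMAP (0.3 equiv), CH2Cl2, 0 °C to rt
Reagents that add atoms: none
Why: Steglich-type O-acylation of the enolised trione followed by DMAP-mediated O-to-C acyl transfer, a known direct C-acylation of cyclic 1,3-diones with carboxylic acids, places the acyl group on the unsubstituted ring carbon as the chelated triketone, the tertiary alcohols do not react, and the low temperature limits epimerisation of the acid α-centre.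

Step 14
Reactants: 22 the acyl trione; 23 prenyl acetate
Product: 24 target compound CNP0236509.3
Conditions: Pd2(dba)3·CHCl3 (2.5 mol%), (R,R)-DACH-phenyl Trost ligand (7.5 mol%), Et3N (1.1 equiv), CH2Cl2, 0 °C to rt
Reagents that add atoms: none
Why: Proposed new method: ionisation of prenyl acetate by zerovalent palladium gives a π-prenyl complex that the methyl-bearing ring carbon of the delocalised acyl-trione anion should attack at its unsubstituted terminus (alkylation at the acyl-bearing carbon would destroy the chelated triketone), and because the spiro ring is too remote to bias the faces of the planar nucleophile, the chiral ligand pocket is relied on to place prenyl on the face cis to the ring CH2 attached to the ring-fusion carbon, the sense of induction of the (R,R) ligand to be confirmed on the first run; the closest known reaction types are the palladium-catalysed Tsuji–Trost C-prenylation of acylphloroglucinols and Trost asymmetric allylic alkylation of prochiral cyclic β-dicarbonyl nucleophiles to quaternary centres.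

**Compound list**

1 | 2,6-dimethoxytoluene | Cc1c(OC)cccc1OC | starting material
2 | 2-(3,5-dimethoxy-4-methylphenyl)-4,4,5,5-tetramethyl-1,3,2-dioxaborolane | Cc1c(OC)cc(cc1OC)B1OC(C)(C)C(C)(C)O1 | intermediate
3 | 3,5-dimethoxy-4-methylphenol | Cc1c(OC)cc(O)cc1OC | intermediate
4 | 2-iodo-3,5-dimethoxy-4-methylphenol | Cc1c(OC)cc(O)c(I)c1OC | intermediate
5 | tert-butyl(2-iodo-3,5-dimethoxy-4-methylphenoxy)dimethylsilane | Cc1c(OC)cc(O[Si](C)(C)C(C)(C)C)c(I)c1OC | intermediate
6 | (S)-(+)-linalool, (3S)-3,7-dimethylocta-1,6-dien-3-ol | CC(C)=CCC[C@@](C)(C=C)O | starting material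
7 | (2E,6S)-2,6-dimethylocta-2,7-diene-1,6-diol | OC/C(C)=C/CC[C@@](C)(C=C)O | intermediate
8 | (2E,6S)-6-hydroxy-2,6-dimethylocta-2,7-dien-1-yl methanesulfonate | CS(=O)(=O)OC/C(C)=C/CC[C@@](C)(C=C)O | intermediate
9 | (3S,6E)-8-chloro-3,7-dimethylocta-1,6-dien-3-ol | ClC/C(C)=C/CC[C@@](C)(C=C)O | intermediate
10 | chloromagnesium alkoxide of the allylmagnesium chloride from 9 | Cl[Mg]C/C(C)=C/CC[C@@](C)(C=C)O[Mg]Cl | intermediate
11 | all-cis cyclopentylmethylmagnesium chloride (chloromagnesium alkoxide; OMgCl, CH2MgCl and isopropenyl on one face) | Cl[Mg]C[C@@H]1[C@@H](CC[C@]1(C)O[Mg]Cl)C(C)=C | intermediate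
12 | corresponding cyclopentylmethylzinc chloride | Cl[Zn]C[C@@H]1[C@@H](CC[C@]1(C)O[Mg]Cl)C(C)=C | intermediate
13 | tert-butyl(2-{[(1R,2S,5R)-2-hydroxy-2-methyl-5-(prop-1-en-2-yl)cyclopentyl]methyl}-3,5-dimethoxy-4-methylphenoxy)dimethylsilane | Cc1c(OC)cc(O[Si](C)(C)C(C)(C)C)c(C[C@@H]2[C@@H](CC[C@]2(C)O)C(C)=C)c1OC | intermediate
14 | 2-[(1R,2R,3S)-2-{[2-(tert-butyldimethylsilyloxy)-4,6-dimethoxy-5-methylphenyl]methyl}-3-hydroxy-3-methylcyclopentyl]prop-2-en-1-ol | Cc1c(OC)cc(O[Si](C)(C)C(C)(C)C)c(C[C@@H]2[C@@H](CC[C@]2(C)O)C(=C)CO)c1OC | intermediate
15 | 2-{[(1R,2S,5R)-2-hydroxy-5-(3-hydroxyprop-1-en-2-yl)-2-methylcyclopentyl]methyl}-3,5-dimethoxy-4-methylphenol | Cc1c(OC)cc(O)c(C[C@@H]2[C@@H](CC[C@]2(C)O)C(=C)CO)c1OC | intermediate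
16 | eight-membered aryl allyl ether (cyclopenta-fused 3-methylidene-1-benzoxocine; carbinol carbon S, ring-fusion carbons R,R; dimethoxy, methyl on the arene) | Cc1c(OC)cc2c(c1OC)C[C@@H]1[C@@H](CC[C@]1(C)O)C(=C)CO2 | intermediate
17 | (1'S,3a'R,7a'R)-1'-hydroxy-2,4-dimethoxy-1',3-dimethyl-4'-methylideneoctahydrospiro[cyclohexa-2,4-diene-1,6'-inden]-6-one (C-6 carbonyl on the face of the ring-fusion hydrogens) | CC1=C(OC)[C@]2(C[C@@H]3[C@@H](CC[C@]3(C)O)C(=C)C2)C(=O)C=C1OC | intermediate
18 | (1'S,3a'R,4'S,7a'R)-1',4'-dihydroxy-2,4-dimethoxy-1',3,4'-trimethyloctahydrospiro[cyclohexa-2,4-diene-1,6'-inden]-6-one | CC1=C(OC)[C@]2(C[C@@H]3[C@@H](CC[C@]3(C)O)[C@@](C)(O)C2)C(=O)C=C1OC | intermediate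
19 | (1'S,3a'R,4'S,7a'R)-1',4'-dihydroxy-1',3,4'-trimethyloctahydrospiro[cyclohexane-1,6'-indene]-2,4,6-trione, dienol form | CC1=C(O)[C@]2(C[C@@H]3[C@@H](CC[C@]3(C)O)[C@@](C)(O)C2)C(=O)C=C1O | intermediate
20 | (R)-2-methylbutanoic acid | CC[C@@H](C)C(=O)O | starting material
21 | enol (R)-2-methylbutanoate of 19 (ester on the enol oxygen next to the unsubstituted ring carbon) | CC1=C(O)[C@]2(C[C@@H]3[C@@H](CC[C@]3(C)O)[C@@](C)(O)C2)C(=O)C=C1OC(=O)[C@H](C)CC | intermediate
22 | 5-[(2R)-2-methylbutanoyl] derivative of 19, enolised triketone | CC[C@@H](C)C(=O)C1=C(O)C(C)=C(O)[C@]2(C[C@@H]3[C@@H](CC[C@]3(C)O)[C@@](C)(O)C2)C1=O | intermediate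
23 | prenyl acetate, 3-methylbut-2-en-1-yl acetate | CC(=O)OCC=C(C)C | starting material
24 | CNP0236509.3: spiro[cyclohexane-1,6'-octahydroindene]-2,4,6-trione with 3-methyl, 3-(3-methylbut-2-enyl), 5-[(2R)-2-methylbutanoyl], 1',4'-dihydroxy and 1',4'-dimethyl groups, enol form | CC[C@@H](C)C(=O)C1=C(O)[C@](C)(CC=C(C)C)C(=O)[C@]2(C[C@@H]3[C@@H](CC[C@]3(C)O)[C@@](C)(O)C2)C1=O | target

**Step count and risks**

Total step count: 14. Longest linear sequence: 12 steps (steps 1–3, then 6–14, from 2,6-dimethoxytoluene); the linalool branch is 11 steps.

Steps most likely to fail: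

1. Step 10 (key step, proposed new method). The sigmatropic shift may be too slow below the temperature at which the tertiary alcohol dehydrates, or the ether may drain into the bridged adduct at the free ortho carbon. Fallback: setting out from 16, the allyl aryl ether is ionised with Pd(PPh3)4 (5 mol%, zerovalent palladium) in THF at 50 °C; the tethered π-allyl/phenoxide pair recombines at the substituted ortho carbon (known Tsuji–Trost dearomative C-allylation of phloroglucinol phenoxides, and known palladium cleavage of allyl aryl ethers). This comes back to the route at 17, with the spiro epimer, if formed, removed by chromatography; no new compound arises (F0).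

2. Step 14 (proposed new method). Facial selection by the ligand may be poor or mismatched, or O-prenylation may compete. Fallback: setting out from 22, classical base-mediated dearomative C-alkylation with prenyl bromide (CC(C)=CCBr) and NaOMe in MeOH at 0 °C gives 24 together with the epimer at the methyl/prenyl carbon F1; the two diastereomers are separated by preparative HPLC and the route is rejoined at 24.

3. Step 9. Oligomerisation may outrun the eight-membered ring closure, or the ring carbon may be alkylated instead of oxygen. Fallback: setting out from 14, the primary allylic alcohol is converted with methyl chloroformate and pyridine into the allylic methyl carbonate F2, and the aryl silyl ether is removed with HF·pyridine to give the phenol carbonate F3. Decarboxylative palladium-catalysed allylic etherification (Pd2(dba)3, dppf, zerovalent palladium, THF, 0 °C, 0.002 M) then closes the ether through the kinetically preferred O-attack on the symmetric π-allyl unit and comes back to the route at 16.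

Further compounds
F0 | step 10 | none | none
F1 | step 14 | epimer of 24 at the methyl/prenyl-bearing carbon | CC[C@@H](C)C(=O)C1=C(O)[C@@](C)(CC=C(C)C)C(=O)[C@]2(C[C@@H]3[C@@H](CC[C@]3(C)O)[C@@](C)(O)C2)C1=O
F2 | step 9 | allylic methyl carbonate of 14 | Cc1c(OC)cc(O[Si](C)(C)C(C)(C)C)c(C[C@@H]2[C@@H](CC[C@]2(C)O)C(=C)COC(=O)OC)c1OC
F3 | step 9 | allylic methyl carbonate of 15 (free phenol) | Cc1c(OC)cc(O)c(C[C@@H]2[C@@H](CC[C@]2(C)O)C(=C)COC(=O)OC)c1OC
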